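## Retrosynthetic overview
1. The target comes from its hepta-O-benzyl ether by neutral hydrogenolysis as the last step.
2. Ring C (pyranone of the upper, eriodictyol unit) and ring F (pyranone of the lower, naringenin unit) are both opened at O1–C2 in one retrosynthetic move. This gives a bichalcone without stereocentres, the protected form of the chalcone dimer presumed in the biosynthesis. In the forward direction, one catalyst-controlled double chalcone-to-flavanone closure sets C2 and C2'', and C3 follows by equilibration.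
3. The upper Cα=Cβ bond comes from a Knoevenagel condensation of a deoxybenzoin with 3,4-bis(benzyloxy)benzaldehyde.
4. The C3–C8'' bond is made while everything is still acyclic. It comes from an oxidative umpolung (enolonium) coupling of an acetyl carbon with ring carbon C3' of the lower chalcone.
5. Both halves come from 2',4',6'-trihydroxyacetophenone. The aromatic rings are bought, and rings C and F are formed together in the penultimate step.

Assumption: the quinine-derived thiourea is taken to give the 2R series. If the first experiment shows the opposite sense, its commercial quinidine-derived pseudo-enantiomer is used and nothing else changes.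

## Route

Step 1
Reactants: 1 2',4',6'-trihydroxyacetophenone
Product: 2 1-[2,4-bis(benzyloxy)-6-hydroxyphenyl]ethanone
Conditions: BnBr (2.1 equiv), K2CO3, DMF, 60 °C
Reagents that add atoms: benzyl bromide, BrCc1ccccc1
Why: Williamson ether synthesis alkylates the para hydroxyl and one of the two equivalent ortho hydroxyls, while the last ortho hydroxyl is held in a strong hydrogen bond to the acetyl carbonyl and stays free; no stereocentre is formed.

Step 2
Reactants: 2 1-[2,4-bis(benzyloxy)-6-hydroxyphenyl]ethanone; 3 4-(benzyloxy)benzaldehyde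
Product: 4 (E)-1-[2,4-bis(benzyloxy)-6-hydroxyphenyl]-3-[4-(benzyloxy)phenyl]prop-2-en-1-one (lower chalcone)
Conditions: KOH, EtOH, rt; then cold 1 M HCl
Reagents that add atoms: none
Why: Claisen–Schmidt condensation (aldol addition, then E1cB dehydration) gives the (E)-enone, and the strongly basic medium keeps the product as its open phenolate so that ring F is not closed too early.

Step 3
Reactants: 2 1-[2,4-bis(benzyloxy)-6-hydroxyphenyl]ethanone
Product: 5 {1-[2,4-bis(benzyloxy)-6-(trimethylsilyloxy)phenyl]ethenyloxy}trimethylsilane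
Conditions: TMSOTf (2.4 equiv), Et3N, CH2Cl2, 0 °C
Reagents that add atoms: trimethylsilyl trifluoromethanesulfonate, C[Si](C)(C)OS(=O)(=O)C(F)(F)F
Why: Soft enolisation with a silyl triflate and a tertiary amine turns the methyl ketone into its silyl enol ether and caps the phenol at the same time, which prepares the acetyl carbon for polarity inversion.

Step 4
Reactants: 5 {1-[2,4-bis(benzyloxy)-6-(trimethylsilyloxy)phenyl]ethenyloxy}trimethylsilane; 4 lower chalcone
Product: 7 (E)-1-{4,6-bis(benzyloxy)-3-[2-(2,4-bis(benzyloxy)-6-hydroxyphenyl)-2-oxoethyl]-2-hydroxyphenyl}-3-[4-(benzyloxy)phenyl]prop-2-en-1-one (deoxybenzoin–chalcone), via enolonium species 6 (not isolated)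
Conditions: PhI(OAc)2, BF3·OEt2, CH2Cl2, −78 °C; then 4, −78 to −20 °C; aqueous work-up
Reagents that add atoms: none
Why: This is an umpolung α-arylation of a ketone through an enolonium species, in which the BF3-activated trivalent-iodine reagent makes the enol ether terminus electrophilic and C3' of 4 (ortho to the free phenol, the site where this ring type is halogenated, formylated and C-glycosylated) attacks it in Friedel–Crafts fashion with loss of iodobenzene, so the future C3–C8'' bond is formed oxidatively before any heterocycle or stereocentre exists.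

Step 5
Reactants: 7 deoxybenzoin–chalcone; 8 3,4-bis(benzyloxy)benzaldehyde
Product: 10 (E)-1-{4,6-bis(benzyloxy)-3-[(E)-1-(2,4-bis(benzyloxy)-6-hydroxyphenyl)-3-(3,4-bis(benzyloxy)phenyl)-1-oxoprop-2-en-2-yl]-2-hydroxyphenyl}-3-[4-(benzyloxy)phenyl]prop-2-en-1-one (bichalcone), via racemic trans-chromanone 9 (not isolated)
Conditions: piperidine (cat.), AcOH (cat.), PhMe, reflux, Dean–Stark; then KOH, EtOH–THF, 0 °C; then cold 1 M HCl to pH 5; used crude
Reagents that add atoms: none
Why: Knoevenagel-type aldol condensation of the activated deoxybenzoin methylene gives the α-aryl chalcone, its closure under the amine to the racemic trans-chromanone pulls the crowded condensation forward, and excess hydroxide then reopens that ring by E1cB retro-oxa-Michael reaction to the phenolate (the way flavanones are turned into isolable chalcones after a cold acid quench), which erases the uncontrolled stereocentres.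

Step 6
Reactants: 10 bichalcone
Product: 11 (2R,3S)-5,7-bis(benzyloxy)-2-[3,4-bis(benzyloxy)phenyl]-3-{(2R)-5,7-bis(benzyloxy)-2-[4-(benzyloxy)phenyl]-4-oxochroman-8-yl}chroman-4-one
Conditions: 1-[3,5-bis(trifluoromethyl)phenyl]-3-[(8α,9S)-6'-methoxycinchonan-9-yl]thiourea (20 mol%), PhMe, 0 °C to rt; chromatography
Reagents that add atoms: none
Why: Proposed new method: the quinuclidine nitrogen of the bifunctional catalyst deprotonates each chelated phenol while the thiourea hydrogen-bonds the neighbouring enone carbonyl, so both 6-endo-trig oxa-Michael closures (the laboratory counterpart of chalcone isomerase; 5-endo attack of the lower phenol on the upper enone is geometrically disfavoured) occur with the same local facial sense and give 2R and 2''R, the basic catalyst then equilibrates the acidic C3–H to the trans-diequatorial 3S epimer, and because two like-sensed events are coupled most of the minor enantiomer is diverted into separable diastereomers (Horeau amplification); the closest known reaction types are the cinchona-alkaloid-catalysed oxa-Michael cyclisation of o-tigloylphenols to 2,3-disubstituted chromanones and the cinchona-thiourea-catalysed cyclisation of α-activated 2'-hydroxychalcones to flavanones.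

Step 7
Reactants: 11 hepta-O-benzyl ether
Product: 12 (2R,3S)-2-(3,4-dihydroxyphenyl)-5,7-dihydroxy-3-[(2R)-5,7-dihydroxy-2-(4-hydroxyphenyl)-4-oxochroman-8-yl]chroman-4-one (CNP0105436.3)
Conditions: H2 (1 atm), Pd(OH)2/C, THF–MeOH, rt
Reagents that add atoms: none
Why: Catalytic hydrogenolysis cleaves all seven benzyl aryl ethers under neutral conditions, so neither retro-oxa-Michael opening at C2 or C2'' nor enolisation at C3 can scramble the three stereocentres.

## Compound list
1 | 2',4',6'-trihydroxyacetophenone | CC(=O)c1c(O)cc(O)cc1O | starting material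
2 | 1-[2,4-bis(benzyloxy)-6-hydroxyphenyl]ethanone | CC(=O)c1c(O)cc(OCc2ccccc2)cc1OCc1ccccc1 | intermediate
3 | 4-(benzyloxy)benzaldehyde | O=Cc1ccc(OCc2ccccc2)cc1 | starting material
4 | lower chalcone, (E)-1-[2,4-bis(benzyloxy)-6-hydroxyphenyl]-3-[4-(benzyloxy)phenyl]prop-2-en-1-one | O=C(/C=C/c1ccc(OCc2ccccc2)cc1)c1c(O)cc(OCc2ccccc2)cc1OCc1ccccc1 | intermediate
5 | bis-silyl enol ether of 2 | C=C(O[Si](C)(C)C)c1c(O[Si](C)(C)C)cc(OCc2ccccc2)cc1OCc1ccccc1 | intermediate
6 | O-bound enolonium species, 1-arylvinyl acetoxy(phenyl)iodane (BF3-activated, not isolated) | C=C(OI(OC(C)=O)c1ccccc1)c1c(O[Si](C)(C)C)cc(OCc2ccccc2)cc1OCc1ccccc1 | intermediate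
7 | deoxybenzoin–chalcone | O=C(/C=C/c1ccc(OCc2ccccc2)cc1)c1c(O)c(CC(=O)c2c(O)cc(OCc3ccccc3)cc2OCc2ccccc2)c(OCc2ccccc2)cc1OCc1ccccc1 | intermediate
8 | 3,4-bis(benzyloxy)benzaldehyde | O=Cc1ccc(OCc2ccccc2)c(OCc2ccccc2)c1 | starting material
9 | rac-(2R*,3S*)-5,7-bis(benzyloxy)-2-[3,4-bis(benzyloxy)phenyl]-3-{4,6-bis(benzyloxy)-2-hydroxy-3-[(E)-3-(4-benzyloxyphenyl)prop-2-enoyl]phenyl}chroman-4-one (racemic, one enantiomer drawn, not isolated) | O=C(/C=C/c1ccc(OCc2ccccc2)cc1)c1c(O)c([C@@H]2C(=O)c3c(OCc4ccccc4)cc(OCc4ccccc4)cc3O[C@H]2c2ccc(OCc3ccccc3)c(OCc3ccccc3)c2)c(OCc2ccccc2)cc1OCc1ccccc1 | intermediate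
10 | bichalcone, both enones (E), no stereocentre | O=C(/C=C/c1ccc(OCc2ccccc2)cc1)c1c(O)c(/C(=C\c2ccc(OCc3ccccc3)c(OCc3ccccc3)c2)C(=O)c2c(O)cc(OCc3ccccc3)cc2OCc2ccccc2)c(OCc2ccccc2)cc1OCc1ccccc1 | intermediate
11 | (2R,3S,2''R)-hepta-O-benzyl ether of the target | O=C1C[C@H](c2ccc(OCc3ccccc3)cc2)Oc2c1c(OCc1ccccc1)cc(OCc1ccccc1)c2[C@@H]1C(=O)c2c(OCc3ccccc3)cc(OCc3ccccc3)cc2O[C@H]1c1ccc(OCc2ccccc2)c(OCc2ccccc2)c1 | intermediate
12 | CNP0105436.3, (2R,3S,2''R)-eriodictyol-(3→8'')-naringenin | O=C1C[C@H](c2ccc(O)cc2)Oc2c1c(O)cc(O)c2[C@@H]1C(=O)c2c(O)cc(O)cc2O[C@H]1c1ccc(O)c(O)c1 | target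

## Step count and risks
Total steps: 7. Longest linear sequence: 6 (steps 1, 3, 4, 5, 6, 7).

Slow rotation about C3–C8'' is expected to give NMR-visible rotamers of 11 and 12. These are not separable stereoisomers.

**Step 6 (most likely to fail).** Unactivated, donor-substituted chalcones may close slowly or with low selectivity, and the upper ring may reopen under the base.
- The fallback replaces asymmetric closure by resolution. It sets out from 10 and comes back at 11.
- 10 is closed without stereocontrol (NaOAc, EtOH, reflux) to the mixture of 2,3-trans stereoisomers F5.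
- Silica gel separates the two racemic diastereomers. One of them consists of 11 and its mirror image ent-11 F6.
- Kinetic resolution by asymmetric transfer hydrogenation follows, with RuCl[(S,S)-TsDPEN](p-cymene) or its mirror image (whichever is matched to the 2''S series) and HCO2H–Et3N.
- This reduces the less hindered lower carbonyl of F6 to the cis-flavan-4-ol F7 and leaves 11, which is isolated by chromatography.

**Step 4.** The enolonium may be lost to intramolecular O-alkylation by the ortho oxygen, giving a coumaranone, or it may attack 4 at C5'.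
- The fallback uses the ortho oxygen productively. It sets out from 2 and comes back at 7.
- 2 is oxidised with SeO2 (dioxane–water, reflux) to the arylglyoxal, isolated as its cyclic hemiacetal 4,6-bis(benzyloxy)-2-hydroxybenzofuran-3(2H)-one F1.
- TsOH-catalysed Friedel–Crafts replacement of the hemiacetal hydroxyl by C3 of a second molecule of 2 gives 2-[3-acetyl-4,6-bis(benzyloxy)-2-hydroxyphenyl]-4,6-bis(benzyloxy)benzofuran-3(2H)-one F2.
- Zn in AcOH cleaves the α-aryloxy ketone C–O bond to 2-[3-acetyl-4,6-bis(benzyloxy)-2-hydroxyphenyl]-1-[2,4-bis(benzyloxy)-6-hydroxyphenyl]ethanone F3.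
- Claisen–Schmidt condensation of the acetyl group of F3 with 3 (KOH, EtOH) gives 7.

**Step 5.** The methylene is flanked by two doubly ortho-substituted aryl groups and may not condense.
- The fallback makes the Cα–Cβ bond by irreversible alkylation and adjusts the oxidation state afterwards. It sets out from 7 and comes back at 9.
- The trianion of 7 (KHMDS, THF, −78 °C) is C-benzylated with commercial 3,4-bis(benzyloxy)benzyl chloride to the racemic α-aryl dihydrochalcone F4.
- DDQ (CH2Cl2, 0 °C) abstracts hydride from the dialkoxybenzylic CH2 to give a quinone-methide-like cation. The neighbouring phenol traps it and gives 9.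
- 9 is opened to 10 with KOH and a cold acid quench as in step 5.

Further compounds
F1 | step 4 | 4,6-bis(benzyloxy)-2-hydroxybenzofuran-3(2H)-one (racemic hemiacetal) | O=C1C(O)Oc2cc(OCc3ccccc3)cc(OCc3ccccc3)c21
F2 | step 4 | 2-[3-acetyl-4,6-bis(benzyloxy)-2-hydroxyphenyl]-4,6-bis(benzyloxy)benzofuran-3(2H)-one (racemic) | O=C1C(c2c(O)c(C(C)=O)c(OCc3ccccc3)cc2OCc2ccccc2)Oc2cc(OCc3ccccc3)cc(OCc3ccccc3)c21
F3 | step 4 | 2-[3-acetyl-4,6-bis(benzyloxy)-2-hydroxyphenyl]-1-[2,4-bis(benzyloxy)-6-hydroxyphenyl]ethanone | CC(=O)c1c(O)c(CC(=O)c2c(O)cc(OCc3ccccc3)cc2OCc2ccccc2)c(OCc2ccccc2)cc1OCc1ccccc1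
F4 | step 5 | α-aryl dihydrochalcone from C-benzylation of 7 (racemic) | O=C(/C=C/c1ccc(OCc2ccccc2)cc1)c1c(O)c(C(Cc2ccc(OCc3ccccc3)c(OCc3ccccc3)c2)C(=O)c2c(O)cc(OCc3ccccc3)cc2OCc2ccccc2)c(OCc2ccccc2)cc1OCc1ccccc1
F5 | step 6 | stereoisomer mixture of the hepta-O-benzyl biflavanone | O=C1CC(c2ccc(OCc3ccccc3)cc2)Oc2c1c(OCc1ccccc1)cc(OCc1ccccc1)c2C1C(=O)c2c(OCc3ccccc3)cc(OCc3ccccc3)cc2OC1c1ccc(OCc2ccccc2)c(OCc2ccccc2)c1
F6 | step 6 | ent-11, the (2S,3R,2''S) enantiomer | O=C1C[C@@H](c2ccc(OCc3ccccc3)cc2)Oc2c1c(OCc1ccccc1)cc(OCc1ccccc1)c2[C@H]1C(=O)c2c(OCc3ccccc3)cc(OCc3ccccc3)cc2O[C@@H]1c1ccc(OCc2ccccc2)c(OCc2ccccc2)c1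
F7 | step 6 | (2S,3R,2''S,4''S)-flavan-4''-ol from reduction of ent-11 | O[C@H]1C[C@@H](c2ccc(OCc3ccccc3)cc2)Oc2c1c(OCc1ccccc1)cc(OCc1ccccc1)c2[C@H]1C(=O)c2c(OCc3ccccc3)cc(OCc3ccccc3)cc2O[C@@H]1c1ccc(OCc2ccccc2)c(OCc2ccccc2)c1
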